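The 3,7-dioxabicyclo[3.3.0]octane core is numbered C1/C5 (ring fusion), C2/C6 (aryl carbons), O3/O7 and C4/C8 (methylenes), and everything rests on the C1–C5 fusion bond. One palladium-catalysed borylative 1,6-enyne cyclisation closes ring A (C1–C2–O3–C4–C5), sets C1 trans to the C2 aryl, puts boron on C8 and turns the aryl alkyne into a (Z)-C5=C6 benzylidene, a masked benzylic C6 whose geometry later fixes C5 and C6. It exploits the fact that the vinyl group (C1–C8) and the aryl alkyne (C5–C6) both hang on the C2–O3–C4 ether: the precursor is an (S)-1-arylallyl 3-arylpropargyl ether. Syn hydroboration and O7–C8 closure of ring B finish the exo,exo furofuran.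

Key step: step 6

Remark: the target is read as the exo,exo isomer (1R,2S,5R,6S) of the bicyclic core, and the core locants defined above are used for the corresponding atoms of every intermediate.

Step 1
Reactants: 1 3-hydroxy-4,5-dimethoxybenzaldehyde; 2 chlorotriisopropylsilane
Product: 3 3,4-dimethoxy-5-(triisopropylsilyloxy)benzaldehyde
Conditions: TIPSCl (1.2 equiv), imidazole (2.5 equiv), DMF, rt
Reagents that add atoms: chlorotriisopropylsilane, CC(C)[Si](Cl)(C(C)C)C(C)C
Why: Imidazole-promoted silyl ether formation masks the only acidic proton with a bulky group that should tolerate the Grignard reagent, NaH, borane and perborate used later and that fluoride removes at the end.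

Step 2
Reactants: 3 3,4-dimethoxy-5-(triisopropylsilyloxy)benzaldehyde; 4 vinylmagnesium bromide
Product: 5 rac-1-[3,4-dimethoxy-5-(triisopropylsilyloxy)phenyl]prop-2-en-1-ol
Conditions: CH2=CHMgBr (1.2 equiv), THF, −78 → 0 °C; aq NH4Cl
Reagents that add atoms: vinylmagnesium bromide, C=C[Mg]Br
Why: Grignard 1,2-addition to the aryl aldehyde should give the secondary allylic alcohol as the racemate, which is resolved in the next step.

Step 3
Reactants: 5 rac-1-[3,4-dimethoxy-5-(triisopropylsilyloxy)phenyl]prop-2-en-1-ol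
Product: 6 (S)-1-[3,4-dimethoxy-5-(triisopropylsilyloxy)phenyl]prop-2-en-1-ol
Conditions: Ti(OiPr)4 (0.15 equiv), L-(+)-DIPT (0.2 equiv), t-BuOOH (0.6 equiv), 4 Å MS, CH2Cl2, −20 °C
Reagents that add atoms: none
Why: Sharpless kinetic resolution, in which the L-(+)-tartrate catalyst is expected to epoxidise the (R)-enantiomer much faster, so that stopping just past half conversion should leave the (S)-alcohol, which carries the future C2 stereocentre, enantioenriched and easily separated from the polar epoxy alcohol.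

Step 4
Reactants: 6 (S)-1-[3,4-dimethoxy-5-(triisopropylsilyloxy)phenyl]prop-2-en-1-ol; 7 propargyl bromide
Product: 8 {2,3-dimethoxy-5-[(1S)-1-(prop-2-yn-1-yloxy)prop-2-en-1-yl]phenoxy}triisopropylsilane
Conditions: NaH (1.2 equiv), propargyl bromide (1.5 equiv), Bu4NI (cat.), THF, 0 °C → rt
Reagents that add atoms: propargyl bromide, C#CCBr
Why: Williamson ether synthesis in which the sodium alkoxide displaces the primary propargylic bromide by SN2 at oxygen, so the carbinol stereocentre is untouched, and the hindered aryl silyl ether should survive NaH in THF at this temperature.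

Step 5
Reactants: 8 {2,3-dimethoxy-5-[(1S)-1-(prop-2-yn-1-yloxy)prop-2-en-1-yl]phenoxy}triisopropylsilane; 9 5-iodo-1,2,3-trimethoxybenzene
Product: 10 triisopropyl{2,3-dimethoxy-5-[(1S)-1-{[3-(3,4,5-trimethoxyphenyl)prop-2-yn-1-yl]oxy}prop-2-en-1-yl]phenoxy}silane
Conditions: PdCl2(PPh3)2 (2 mol %), CuI (4 mol %), Et3N, THF, rt
Reagents that add atoms: 5-iodo-1,2,3-trimethoxybenzene, COc1cc(I)cc(OC)c1OC
Why: Sonogashira coupling of the terminal alkyne with the aryl iodide should run at room temperature without affecting the allylic ether, the vinyl group or the silyl ether.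

Step 6
Reactants: 10 triisopropyl{2,3-dimethoxy-5-[(1S)-1-{[3-(3,4,5-trimethoxyphenyl)prop-2-yn-1-yl]oxy}prop-2-en-1-yl]phenoxy}silane; 11 bis(pinacolato)diboron
Product: 12 2-{[(2S,3S,4Z)-2-[3,4-dimethoxy-5-(triisopropylsilyloxy)phenyl]-4-(3,4,5-trimethoxybenzylidene)tetrahydrofuran-3-yl]methyl}-4,4,5,5-tetramethyl-1,3,2-dioxaborolane
Conditions: Pd(OAc)2 (5 mol %), B2pin2 (1.3 equiv), MeOH (1.5 equiv), toluene, 50 °C
Reagents that add atoms: bis(pinacolato)diboron, CC1(C)OB(OC1(C)C)B1OC(C)(C)C(C)(C)O1
Why: A palladium hydride generated from Pd(OAc)2, B2pin2 and MeOH should add syn across the aryl alkyne with the metal on C5 and hydrogen on benzylic C6, the C5 alkenylpalladium then inserts the tethered vinyl group to form C1–C5, and the primary C8–palladium bond is transmetalated by the diboron and reductively eliminated as C8–Bpin, methanol regenerating the hydride. The closest known reaction type is the palladium-catalysed borylative cyclisation of 1,6-enynes with a diboron reagent. Ring A (C1–C2–O3–C4–C5) closes in the 5-exo-trig mode. The new stereocentre C1 is controlled by C2, because the C2 aryl should occupy a pseudo-equatorial site of the envelope-like insertion transition state, which places the C8 arm trans to it. The step needs regioselective hydropalladation, boryl transfer faster than β-hydride elimination from C8–palladium, and a single alkene geometry; these are secured by chelation of the vinyl group (only the C5-palladated isomer can cyclise), by the excess diboron at a phosphine-free metal centre, and by the syn addition, which gives the Z alkene with the aryl cis to C4.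

Step 7
Reactants: 12 2-{[(2S,3S,4Z)-2-[3,4-dimethoxy-5-(triisopropylsilyloxy)phenyl]-4-(3,4,5-trimethoxybenzylidene)tetrahydrofuran-3-yl]methyl}-4,4,5,5-tetramethyl-1,3,2-dioxaborolane
Product: 14 (S)-{(3R,4R,5S)-5-[3,4-dimethoxy-5-(triisopropylsilyloxy)phenyl]-4-(hydroxymethyl)tetrahydrofuran-3-yl}(3,4,5-trimethoxyphenyl)methanol, via C6 alkylborane 13 (not isolated)
Conditions: BH3·THF (2.5 equiv), THF, 0 °C → rt; then NaBO3·4H2O, THF/H2O, rt
Reagents that add atoms: sodium perborate (used as NaBO3·4H2O), [Na+].[Na+].O[B-]1(O)OO[B-](O)(O)OO1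
Why: Brown hydroboration–oxidation, in which borane should add H–B syn across the (Z)-benzylidene from the face anti to the C8 arm on the adjacent C1, with boron on the less substituted benzylic C6 and hydrogen on C5 cis to H1, after which perborate converts both C–B bonds into C–O bonds with retention, so that the alkene geometry is translated into the C5 and C6 configurations of the exo aryl.

Step 8
Reactants: 14 (S)-{(3R,4R,5S)-5-[3,4-dimethoxy-5-(triisopropylsilyloxy)phenyl]-4-(hydroxymethyl)tetrahydrofuran-3-yl}(3,4,5-trimethoxyphenyl)methanol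
Product: 16 (1R,2S,5R,6S)-2-[3,4-dimethoxy-5-(triisopropylsilyloxy)phenyl]-6-(3,4,5-trimethoxyphenyl)-3,7-dioxabicyclo[3.3.0]octane, via primary tosylate 15 (not isolated)
Conditions: TsCl (1.1 equiv), pyridine, 0 °C → rt; then 50 °C
Reagents that add atoms: none
Why: Selective sulfonylation of the primary C8 hydroxyl followed by intramolecular Williamson etherification (5-exo-tet attack of the C6 hydroxyl on C8) closes ring B without breaking a bond to any stereocentre, so C6 keeps its configuration and the ring fusion can only be cis.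

Step 9
Reactants: 16 (1R,2S,5R,6S)-2-[3,4-dimethoxy-5-(triisopropylsilyloxy)phenyl]-6-(3,4,5-trimethoxyphenyl)-3,7-dioxabicyclo[3.3.0]octane
Product: 17 5-[(1S,3aR,4S,6aR)-4-(3,4,5-trimethoxyphenyl)tetrahydro-1H,3H-furo[3,4-c]furan-1-yl]-2,3-dimethoxyphenol
Conditions: TBAF (1.2 equiv), AcOH (1.2 equiv), THF, 0 °C
Reagents that add atoms: none
Why: Fluoride-mediated desilylation cleaves the aryl Si–O bond selectively, the acetic acid buffer keeps the liberated electron-rich phenol protonated, and the benzylic ethers of the furofuran are inert under these conditions.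

Compound list

1 | 3-hydroxy-4,5-dimethoxybenzaldehyde | COc1cc(C=O)cc(O)c1OC | starting material
2 | chlorotriisopropylsilane | CC(C)[Si](Cl)(C(C)C)C(C)C | starting material
3 | 3,4-dimethoxy-5-(triisopropylsilyloxy)benzaldehyde | COc1cc(C=O)cc(O[Si](C(C)C)(C(C)C)C(C)C)c1OC | intermediate
4 | vinylmagnesium bromide | C=C[Mg]Br | starting material
5 | rac-1-[3,4-dimethoxy-5-(triisopropylsilyloxy)phenyl]prop-2-en-1-ol | COc1cc(cc(O[Si](C(C)C)(C(C)C)C(C)C)c1OC)C(O)C=C | intermediate
6 | (S)-1-[3,4-dimethoxy-5-(triisopropylsilyloxy)phenyl]prop-2-en-1-ol | COc1cc(cc(O[Si](C(C)C)(C(C)C)C(C)C)c1OC)[C@@H](O)C=C | intermediate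
7 | propargyl bromide | C#CCBr | starting material
8 | {2,3-dimethoxy-5-[(1S)-1-(prop-2-yn-1-yloxy)prop-2-en-1-yl]phenoxy}triisopropylsilane | COc1cc(cc(O[Si](C(C)C)(C(C)C)C(C)C)c1OC)[C@@H](OCC#C)C=C | intermediate
9 | 5-iodo-1,2,3-trimethoxybenzene | COc1cc(I)cc(OC)c1OC | starting material
10 | triisopropyl{2,3-dimethoxy-5-[(1S)-1-{[3-(3,4,5-trimethoxyphenyl)prop-2-yn-1-yl]oxy}prop-2-en-1-yl]phenoxy}silane (enyne precursor) | COc1cc(cc(O[Si](C(C)C)(C(C)C)C(C)C)c1OC)[C@@H](OCC#Cc1cc(OC)c(OC)c(OC)c1)C=C | intermediate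
11 | bis(pinacolato)diboron | CC1(C)OB(OC1(C)C)B1OC(C)(C)C(C)(C)O1 | starting material
12 | 2-{[(2S,3S,4Z)-2-[3,4-dimethoxy-5-(triisopropylsilyloxy)phenyl]-4-(3,4,5-trimethoxybenzylidene)tetrahydrofuran-3-yl]methyl}-4,4,5,5-tetramethyl-1,3,2-dioxaborolane | COc1cc(cc(O[Si](C(C)C)(C(C)C)C(C)C)c1OC)[C@H]1OC/C(=C\c2cc(OC)c(OC)c(OC)c2)[C@@H]1CB1OC(C)(C)C(C)(C)O1 | intermediate
13 | C6 alkylborane: syn H–BH2 adduct of 12 across C5=C6, boron on benzylic C6, H5 cis to H1 (drawn as the monoalkylborane) | COc1cc(cc(O[Si](C(C)C)(C(C)C)C(C)C)c1OC)[C@H]1OC[C@H]([C@H](B)c2cc(OC)c(OC)c(OC)c2)[C@@H]1CB1OC(C)(C)C(C)(C)O1 | intermediate (not isolated)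
14 | (S)-{(3R,4R,5S)-5-[3,4-dimethoxy-5-(triisopropylsilyloxy)phenyl]-4-(hydroxymethyl)tetrahydrofuran-3-yl}(3,4,5-trimethoxyphenyl)methanol | COc1cc(cc(O[Si](C(C)C)(C(C)C)C(C)C)c1OC)[C@H]1OC[C@H]([C@H](O)c2cc(OC)c(OC)c(OC)c2)[C@@H]1CO | intermediate
15 | primary tosylate of 14: {(2S,3R,4R)-2-[3,4-dimethoxy-5-(triisopropylsilyloxy)phenyl]-4-[(S)-hydroxy(3,4,5-trimethoxyphenyl)methyl]tetrahydrofuran-3-yl}methyl 4-methylbenzenesulfonate | COc1cc(cc(O[Si](C(C)C)(C(C)C)C(C)C)c1OC)[C@H]1OC[C@H]([C@H](O)c2cc(OC)c(OC)c(OC)c2)[C@@H]1COS(=O)(=O)c1ccc(C)cc1 | intermediate (not isolated)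
16 | (1R,2S,5R,6S)-2-[3,4-dimethoxy-5-(triisopropylsilyloxy)phenyl]-6-(3,4,5-trimethoxyphenyl)-3,7-dioxabicyclo[3.3.0]octane | COc1cc(cc(O[Si](C(C)C)(C(C)C)C(C)C)c1OC)[C@H]1OC[C@H]2[C@@H]1CO[C@@H]2c1cc(OC)c(OC)c(OC)c1 | intermediate
17 | 5-[(1S,3aR,4S,6aR)-4-(3,4,5-trimethoxyphenyl)tetrahydro-1H,3H-furo[3,4-c]furan-1-yl]-2,3-dimethoxyphenol (CNP0181235.1) | COc1cc([C@H]2OC[C@H]3[C@@H]2CO[C@@H]3c2cc(OC)c(OC)c(OC)c2)cc(O)c1OC | target

Total steps: 9. Longest linear sequence: 9 steps (1 → 17).

Steps most likely to fail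

1. Step 6. The C8 alkylpalladium intermediate may lose the β-hydrogen on C1 faster than it is borylated, which would give the cycloisomerised diene. The palladium hydride may also add to the alkyne with the metal on C6, or move the vinyl double bond into conjugation. The fallback sets out from 6 and returns at 16, forming C1–C5 by a radical instead. Alcohol 6, the fast-reacting enantiomer towards the D-(−)-tartrate catalyst, is epoxidised (Ti(OiPr)4, D-(−)-DIPT, t-BuOOH, CH2Cl2, −20 °C) to the anti epoxy alcohol (R)-[3,4-dimethoxy-5-(triisopropylsilyloxy)phenyl][(S)-oxiran-2-yl]methanol F1. Commercial (E)-3-(3,4,5-trimethoxyphenyl)prop-2-en-1-ol is converted with PBr3 into (E)-5-(3-bromoprop-1-en-1-yl)-1,2,3-trimethoxybenzene F2. This bromide alkylates the sodium alkoxide of the epoxy alcohol (NaH, THF, 0 °C, aprotic to keep epoxide migration slow) to give its (E)-3-(3,4,5-trimethoxyphenyl)allyl ether F3. The trivalent titanium reagent Cp2TiCl (from Cp2TiCl2 and Zn, THF, rt) should open the epoxide to the C1 radical with the titanium alkoxide on C8. 5-exo-trig addition to the cinnamyl double bond then forms C1–C5 trans to the C2 aryl, and an iodine quench of the benzylic C6 species lets the C8 alkoxide close ring B, giving 16 directly.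

2. Step 7. The borane may attack the benzylidene from the face syn to the C8 arm, place boron on C5, or react too slowly beside the bulky boronate, so that the relay from alkene geometry to C5 and C6 is eroded. The fallback sets out from 12 and returns at 16. Only the C8–B bond is oxidised (NaBO3·4H2O, THF/H2O, rt) to [(2S,3R,4Z)-2-[3,4-dimethoxy-5-(triisopropylsilyloxy)phenyl]-4-(3,4,5-trimethoxybenzylidene)tetrahydrofuran-3-yl]methanol F4. Ring B is then closed by Brønsted-acid-catalysed intramolecular Markovnikov hydroalkoxylation (TfOH, 5 mol %, CH2Cl2, −20 °C). Protonation at C5 should give the benzylic C6 cation, which only the cis-disposed C8 hydroxyl can capture, with the aryl expected on the convex face. A short reaction time at low temperature limits acid epimerisation at C2 and C6.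

3. Step 8. Sulfonylation may not discriminate cleanly between the two hydroxyls, or the primary sulfonate may be intercepted by chloride or pyridine before the C6 hydroxyl closes the ring. The fallback sets out from 14 and returns at 16, with the roles of the two hydroxyls exchanged. In an acid-catalysed SN1-type cyclodehydration (camphorsulfonic acid, 10 mol %, CH2Cl2, 0 °C) the electron-rich benzylic C6–OH ionises and the C8 hydroxyl captures the cation from the convex face. No new compound is made on the way.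

Further compounds

F1 | step 6 | (R)-[3,4-dimethoxy-5-(triisopropylsilyloxy)phenyl][(S)-oxiran-2-yl]methanol | COc1cc(cc(O[Si](C(C)C)(C(C)C)C(C)C)c1OC)[C@@H](O)[C@@H]1CO1
F2 | step 6 | (E)-5-(3-bromoprop-1-en-1-yl)-1,2,3-trimethoxybenzene | COc1cc(/C=C/CBr)cc(OC)c1OC
F3 | step 6 | (2S)-2-[(R)-[3,4-dimethoxy-5-(triisopropylsilyloxy)phenyl]{[(2E)-3-(3,4,5-trimethoxyphenyl)prop-2-en-1-yl]oxy}methyl]oxirane | COc1cc(cc(O[Si](C(C)C)(C(C)C)C(C)C)c1OC)[C@@H](OC/C=C/c1cc(OC)c(OC)c(OC)c1)[C@@H]1CO1
F4 | step 7 | [(2S,3R,4Z)-2-[3,4-dimethoxy-5-(triisopropylsilyloxy)phenyl]-4-(3,4,5-trimethoxybenzylidene)tetrahydrofuran-3-yl]methanol | COc1cc(cc(O[Si](C(C)C)(C(C)C)C(C)C)c1OC)[C@H]1OC/C(=C\c2cc(OC)c(OC)c(OC)c2)[C@@H]1CO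
F0 | step 8 | none | none
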